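**Plan**

1. Retrosynthesis: remove the C3–Br bond (electrophilic bromination), return the pyrrole ring to an N-Boc indoline, de-aromatize the benzo ring to a cis-3a,7a-dihydro diene, then cut C3a–C4 and C7–C7a, with SO2 put back as a bridge between C4 and C7.
2. Enabling feature: C4–C5(Br)–C6(Br)–C7 of the benzene ring is a symmetric 2,3-dibromobutadiene unit, and the C3a–C7a bond is the C=C of a five-membered enecarbamate, so the carbocycle can be grafted onto a ready-made pyrroline ring.
3. Forward: the five-membered N-ring is bought; the six-membered ring is closed by [4+2] cycloaddition and SO2 extrusion, then aromatized; Boc removal, dehydrogenation of the pyrroline ring and C3 bromination finish the route.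
4. Stereochemistry: the only stereocentres are the transient cis C3a/C7a pair (racemic), set by suprafacial addition to the ring alkene and erased on aromatization.

Key step: step 2

Remark: the target is planar and has no stereogenic element, so the structure given is its only stereoisomer and no asymmetric step is needed.

**Route**

Step 1
Reactants: 1 3,4-dibromothiophene
Product: 3 3,4-dibromothiophene 1,1-dioxide, via 3,4-dibromothiophene 1-oxide 2 (not isolated)
Conditions: (CF3CO)2O, H2O2 (50% aq.), CH2Cl2–MeCN, 0 °C → rt; cold aqueous work-up, product kept cold and used at once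
Reagents that add atoms: trifluoroperacetic acid, OOC(=O)C(F)(F)F, formed in the flask from trifluoroacetic anhydride and hydrogen peroxide, OO, which is the source of both sulfone oxygens
Why: Electrophilic S-oxidation of a thiophene by a peracid, where trifluoroperacetic acid is strong enough for the halogen-deactivated sulfur and the S-oxide 2 is oxidized faster than it forms, so the reaction should run through to the sulfone.

Step 2
Reactants: 3 3,4-dibromothiophene 1,1-dioxide; 4 tert-butyl 2,3-dihydro-1H-pyrrole-1-carboxylate
Product: 6 tert-butyl cis-5,6-dibromo-2,3,3a,7a-tetrahydro-1H-indole-1-carboxylate (racemic), via bridged sulfone cycloadduct 5 (not isolated)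
Conditions: 4 (3 equiv), toluene, 50 °C, slow addition of 3, N2 sweep; filtered through basic alumina and taken on without storage
Reagents that add atoms: none
Why: The non-aromatic, LUMO-lowered sulfone diene 3 and the nitrogen-raised HOMO of enecarbamate 4 should combine in a concerted suprafacial inverse-electron-demand [4+2] cycloaddition that forms C3a–C4 and C7–C7a, after which the strained 7-thiabicyclo[2.2.1]heptene 7,7-dioxide 5 loses SO2 by a thermally allowed cheletropic retro-addition made irreversible by escape of the gas. The closest known reaction type is the Diels–Alder/SO2-extrusion annulation of halogenated thiophene 1,1-dioxides with enol ethers, enamines and simple alkenes. The six-membered carbocycle is closed by intermolecular [4+2] annulation across the C4=C5 bond of the pyrroline, two bonds in one event, and not by cyclization of a chain. C3a and C7a are set cis by suprafacial addition to the cis ring alkene; endo and exo adducts converge on the same racemic diene once the sulfur bridge has gone, and both centres are removed in step 3. The diene is symmetrically substituted, so only one constitution can form, and both bromines arrive on the inner diene carbons, the future C5 and C6. The selectivity needed is cross-cycloaddition over [4+2] self-dimerization of 3, which is secured by adding 3 slowly to an excess of 4, while sweeping out SO2 keeps the medium non-acidic so the carbamate nitrogen is not lost from C7a.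

Step 3
Reactants: 6 tert-butyl cis-5,6-dibromo-2,3,3a,7a-tetrahydro-1H-indole-1-carboxylate
Product: 7 tert-butyl 5,6-dibromoindoline-1-carboxylate
Conditions: DDQ (1.1 equiv), toluene, 0 °C → rt
Reagents that add atoms: none
Why: Quinone dehydrogenation of a cyclohexadiene, in which hydride abstraction from the allylic, nitrogen-flanked C7a–H followed by loss of H-3a is driven by formation of the benzene ring and leaves the carbamate and both C–Br bonds untouched.

Step 4
Reactants: 7 tert-butyl 5,6-dibromoindoline-1-carboxylate
Product: 8 5,6-dibromoindoline (5,6-dibromo-2,3-dihydro-1H-indole)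
Conditions: TFA, CH2Cl2, 0 °C → rt; aq. NaHCO3 work-up
Reagents that add atoms: none
Why: Standard acidolysis of a Boc carbamate (loss of the tert-butyl cation as isobutene, then decarboxylation of the carbamic acid), to which the aryl bromides are inert.

Step 5
Reactants: 8 5,6-dibromoindoline
Product: 9 5,6-dibromo-1H-indole
Conditions: DDQ (1.05 equiv), 1,4-dioxane, rt
Reagents that add atoms: none
Why: Dehydrogenation of a free indoline to the indole by a quinone, a standard transformation driven by aromatization of the pyrrole ring and tolerant of aryl halides.

Step 6
Reactants: 9 5,6-dibromo-1H-indole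
Product: 10 3,5,6-tribromo-1H-indole
Conditions: NBS (1.0 equiv), DMF, 0 °C, dark
Reagents that add atoms: N-bromosuccinimide, O=C1CCC(=O)N1Br
Why: Electrophilic aromatic substitution at C3, the enamine-like and most nucleophilic position of an N–H indole, while the benzo ring is deactivated by its two bromines and one equivalent of NBS should limit attack at C2.

**Compound list**

1 | 3,4-dibromothiophene | Brc1cscc1Br | starting material
2 | 3,4-dibromothiophene 1-oxide | O=S1C=C(Br)C(Br)=C1 | intermediate (not isolated)
3 | 3,4-dibromothiophene 1,1-dioxide | O=S1(=O)C=C(Br)C(Br)=C1 | intermediate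
4 | tert-butyl 2,3-dihydro-1H-pyrrole-1-carboxylate | O=C(OC(C)(C)C)N1CCC=C1 | starting material
5 | tert-butyl 5,6-dibromo-2,3,3a,4,7,7a-hexahydro-4,7-epithioindole-1-carboxylate S,S-dioxide (cis ring fusion, racemic; orientation of the SO2 bridge not assigned) | O=C(OC(C)(C)C)N1CC[C@@H]2[C@H]1C1C(Br)=C(Br)C2S1(=O)=O | intermediate (not isolated)
6 | tert-butyl cis-5,6-dibromo-2,3,3a,7a-tetrahydro-1H-indole-1-carboxylate (racemic, relative configuration shown) | O=C(OC(C)(C)C)N1CC[C@@H]2C=C(Br)C(Br)=C[C@H]12 | intermediate
7 | tert-butyl 5,6-dibromoindoline-1-carboxylate | O=C(OC(C)(C)C)N1CCc2cc(Br)c(Br)cc21 | intermediate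
8 | 5,6-dibromoindoline | Brc1cc2c(cc1Br)CCN2 | intermediate
9 | 5,6-dibromo-1H-indole | Brc1cc2[nH]ccc2cc1Br | intermediate
10 | 3,5,6-tribromo-1H-indole | Brc1cc2[nH]cc(Br)c2cc1Br | target

**Summary**

Total step count: 6. Longest linear sequence: 6 steps (1 → 10); compound 4 enters at step 2.

**Steps most likely to fail, with fallbacks**

Step 2. The sulfone diene may dimerize by [4+2] self-addition faster than it adds to the only moderately electron-rich enecarbamate. The diene product may also lose its carbamate nitrogen from C7a under heat or trace acid, opening the five-membered ring as the carbocycle aromatizes. The fallback sets out from 3 and returns at 7, with the dienophile raised to the lactam oxidation level. Commercial tert-butyl 2-oxopyrrolidine-1-carboxylate is O-silylated (LiHMDS, TBSCl, THF, −78 °C) to the silyl ketene N,O-acetal tert-butyl 5-[(tert-butyldimethylsilyl)oxy]-2,3-dihydro-1H-pyrrole-1-carboxylate F1, a much stronger donor than 4. Its cycloaddition to 3 at or below room temperature should give the bridged sulfone tert-butyl 5,6-dibromo-7a-[(tert-butyldimethylsilyl)oxy]-2,3,3a,4,7,7a-hexahydro-4,7-epithioindole-1-carboxylate S,S-dioxide F2. Loss of SO2 then gives tert-butyl cis-5,6-dibromo-7a-[(tert-butyldimethylsilyl)oxy]-2,3,3a,7a-tetrahydro-1H-indole-1-carboxylate F3. A catalytic amount of CSA should ionize this N,O-acetal to the N-acyliminium ion, and loss of H-3a with expulsion of the silanol delivers 7 directly. The same bonds are formed, but the sensitive diene 6 and the oxidant of step 3 are both avoided.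

Step 1. S-oxidation of the halogen-deactivated thiophene may stall, and the unblocked dioxide (or the transient S-oxide) may be consumed by self-cycloaddition during reaction and isolation. The fallback sets out from 1 and returns at 3. Double α-lithiation and silylation (LDA 2.2 equiv, TMSCl, THF, −78 °C) should give 3,4-dibromo-2,5-bis(trimethylsilyl)thiophene F4, whose more electron-rich sulfur is oxidized by mCPBA (CH2Cl2, rt) to the sterically shielded, storable 3,4-dibromo-2,5-bis(trimethylsilyl)thiophene 1,1-dioxide F5. Fluoride protodesilylation of the two α-sulfonyl vinylsilanes (TBAF·3H2O, THF, −20 °C) in the presence of excess 4 then releases 3 in the flask, where step 2 should consume it before it can dimerize.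

Step 6. Over-bromination at C2 and oxidative or acid-induced decomposition of the unprotected 3-bromoindole may erode the product during reaction and chromatography. The fallback sets out from 9 and returns at 10. N-silylation (NaH, TIPSCl, THF, 0 °C) gives 5,6-dibromo-1-(triisopropylsilyl)-1H-indole F6. The bulky silyl group shields N and C2, so NBS (THF, −78 °C) should give only 3,5,6-tribromo-1-(triisopropylsilyl)-1H-indole F7, a robust compound that can be purified and stored. TBAF (THF, 0 °C) then frees 10 just before use.

**Further compounds**

F1 | step 2 | tert-butyl 5-[(tert-butyldimethylsilyl)oxy]-2,3-dihydro-1H-pyrrole-1-carboxylate | CC(C)(C)OC(=O)N1CCC=C1O[Si](C)(C)C(C)(C)C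
F2 | step 2 | tert-butyl 5,6-dibromo-7a-[(tert-butyldimethylsilyl)oxy]-2,3,3a,4,7,7a-hexahydro-4,7-epithioindole-1-carboxylate S,S-dioxide (cis ring fusion, racemic) | CC(C)(C)OC(=O)N1CC[C@@H]2[C@@]1(O[Si](C)(C)C(C)(C)C)C1C(Br)=C(Br)C2S1(=O)=O
F3 | step 2 | tert-butyl cis-5,6-dibromo-7a-[(tert-butyldimethylsilyl)oxy]-2,3,3a,7a-tetrahydro-1H-indole-1-carboxylate (racemic) | CC(C)(C)OC(=O)N1CC[C@@H]2C=C(Br)C(Br)=C[C@]12O[Si](C)(C)C(C)(C)C
F4 | step 1 | 3,4-dibromo-2,5-bis(trimethylsilyl)thiophene | C[Si](C)(C)c1sc([Si](C)(C)C)c(Br)c1Br
F5 | step 1 | 3,4-dibromo-2,5-bis(trimethylsilyl)thiophene 1,1-dioxide | C[Si](C)(C)C1=C(Br)C(Br)=C([Si](C)(C)C)S1(=O)=O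
F6 | step 6 | 5,6-dibromo-1-(triisopropylsilyl)-1H-indole | CC(C)[Si](C(C)C)(C(C)C)n1ccc2cc(Br)c(Br)cc21
F7 | step 6 | 3,5,6-tribromo-1-(triisopropylsilyl)-1H-indole | CC(C)[Si](C(C)C)(C(C)C)n1cc(Br)c2cc(Br)c(Br)cc21
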